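All runs were computed with constants of no real substance, and the scatter is random.

**Leftover substrate.** The substrate left at the end is my yardstick. I take it as the fraction e^(−n), where n counts the substrate lifetimes passed. Coupling partner with charge c, fed steadily over τ and counted as unconsumed, gives by time t an exposure of c times t squared over 2τ. Then n is k times that exposure, with k the lifetime constant, substrate lifetimes per unit of exposure.

all flasks: substrate 0.30 M
- south: coupling partner 0.25 M (fed, over 12 h); run made earlier
- west: coupling partner 0.80 M (fed, over 12 h); run made earlier
- teal: coupling partner 0.300 M (fed, over 12 h); time 12 h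
- blue: coupling partner 0.600 M (fed, over 12 h); time 12 h
- green: coupling partner 0.900 M (fed, over 12 h); time 12 h

| south: time / h | south: first product / % | west: time / h | west: first product / % |
|---|---|---|---|
| 1.33 | 0.3 | 0.500 | 0.4 |
| 2.50 | 0.9 | 1.50 | 1.3 |
| 4.00 | 2.1 | 3.00 | 3.6 |
| 5.00 | 3.6 | 4.00 | 6.4 |
| 6.00 | 4.9 | 6.00 | 12.9 |

(readings scatter by 0.5 percentage points)



- amount of first product at the end, in percent of the substrate charged, for each flask in turn (teal, blue, green)

**Reading k.** At 6.00 h the south run shows 4.9 % and the west run 12.9 %, each with a scatter of 0.5 percentage points. Pooling the two, I read k = 0.120 M⁻¹ h⁻¹. At 12 h this makes n = 0.215 for teal, 0.431 for blue and 0.646 for green.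

**The bracket.** From above, suppose all reacted substrate stays as first product, so the yield is 1 − e^(−n): 19.4 %, 35.0 %, 47.6 %. From below, suppose first product reacts on with coupling partner at the full rate constant k, so the yield is n·e^(−n): 17.4 %, 28.0 %, 33.9 %. The readings stay below 13 %, and I read no such step from them. I commit to a supposition: two like sites, a follow-on at k/2, and a yield of 2(e^(−n/2) − e^(−n)). That gives 18.3 %, 31.3 %, 40.0 %.

**The forecast.** It says 17 %, 31 % and 41 %, a little below the lower edge of the bracket for teal and inside it for blue and green, with these grounds: “I therefore trim the estimates modestly”.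

**The flasks.** Teal ends with 18.0 % of first product, blue with 30.7 % and green with 39.2 %.

    substrate + coupling partner → first product + released group (k = 0.137 M⁻¹ h⁻¹)
    coupling partner + first product → double product + released group (k = 0.0746 M⁻¹ h⁻¹)

In blue, the second rate constant over the first, the selectivity factor, is 0.54. Taken to green at 6.00 h, k gives n = 0.161, so e^(−n) leaves 85.1 % of the substrate. Green holds 84.3 % of its substrate at that time.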